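The target is epigallocatechin-(4β→6)-epigallocatechin 3-O-gallate. The route rests on forming the interflavan bond between C4 of the upper C-ring and C6 of the lower A-ring last, from two benzyl-protected halves that both derive from (−)-epigallocatechin. In one operation a Lewis acid ionises a 4β-(2-ethoxyethoxy) ether at the upper C4, which is benzylic to the A-ring carrying O5, O7 and O1, and C6 of the lower A-ring, flanked by O5 and O7, attacks trans to the upper 3-OH. Bromine caps secure selectivity: C8-Br on the galloylated lower unit leaves only C6 open, and C6/C8-dibromination of the upper unit excludes self-condensation. One hydrogenolysis then removes every bromine and benzyl group.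

Key step: step 6

Remark on the chemistry (assumption): (−)-epigallocatechin (2R,3R) and 3,4,5-tris(benzyloxy)benzoic acid are taken as commercial. The target's upper unit is (2R,3R,4S), i.e. 2,3-cis-3,4-trans with the C4 aryl group β, and its lower unit is (2R,3R). Usual flavan numbering is used throughout.

Step 1
Reactants: 1 (−)-epigallocatechin
Product: 2 5,7,3',4',5'-penta-O-benzyl-(−)-epigallocatechin
Conditions: BnBr (5.5 equiv), K2CO3 (5.5 equiv), degassed DMF, N2, −10 °C → rt
Reagents that add atoms: benzyl bromide, BrCc1ccccc1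
Why: Williamson etherification with K2CO3 should alkylate only the five phenols and leave the far less acidic secondary 3-OH free, with C2 and C3 untouched under mild, oxygen-free conditions.

Step 2
Reactants: 2 5,7,3',4',5'-penta-O-benzyl-(−)-epigallocatechin
Product: 3 (2R,3R,4S)-4-(2-ethoxyethoxy)-5,7,3',4',5'-penta-O-benzylepigallocatechin
Conditions: DDQ (2.0 equiv), EtOCH2CH2OH (5 equiv), CH2Cl2, rt
Reagents that add atoms: 2-ethoxyethanol, CCOCCO
Why: DDQ-mediated oxidative benzylic C–H etherification should occur at C4, the C–H activated by the O5/O7/O1-substituted A-ring, and the alcohol should enter on the β-face, trans to the 3-OH and away from the α C2-aryl group, which sets C4 as S.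

Step 3
Reactants: 3 (2R,3R,4S)-4-(2-ethoxyethoxy)-5,7,3',4',5'-penta-O-benzylepigallocatechin
Product: 4 (2R,3R,4S)-6,8-dibromo-4-(2-ethoxyethoxy)-5,7,3',4',5'-penta-O-benzylepigallocatechin
Conditions: NBS (2.1 equiv), CH2Cl2, −20 → 0 °C, dark
Reagents that add atoms: N-bromosuccinimide, O=C1CCC(=O)N1Br
Why: Electrophilic aromatic bromination should take C8 and then C6 of the phloroglucinol-type A-ring, whose three ortho/para oxygens make it far more reactive than the pyrogallol-type B-ring, and the neutral conditions should spare the acid-labile C4 ether.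

Step 4
Reactants: 2 5,7,3',4',5'-penta-O-benzyl-(−)-epigallocatechin
Product: 5 8-bromo-5,7,3',4',5'-penta-O-benzyl-(−)-epigallocatechin
Conditions: NBS (1.0 equiv), CH2Cl2, −45 °C → rt
Reagents that add atoms: N-bromosuccinimide, O=C1CCC(=O)N1Br
Why: Electrophilic aromatic bromination of 5,7-di-O-benzyl flavan-3-ols is selective for C8, the A-ring position flanked by only one benzyloxy group, and one equivalent at low temperature should stop at the monobromide.

Step 5
Reactants: 5 8-bromo-5,7,3',4',5'-penta-O-benzyl-(−)-epigallocatechin; 6 3,4,5-tris(benzyloxy)benzoic acid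
Product: 7 8-bromo-5,7,3',4',5'-penta-O-benzylepigallocatechin 3-O-(3,4,5-tri-O-benzylgallate)
Conditions: DCC (1.5 equiv), DMAP (cat.), CH2Cl2, rt
Reagents that add atoms: none
Why: Steglich esterification should acylate the only free hydroxyl, the secondary 3-OH, with retention at C3 because the C3–O bond is not broken.

Step 6
Reactants: 4 (2R,3R,4S)-6,8-dibromo-4-(2-ethoxyethoxy)-5,7,3',4',5'-penta-O-benzylepigallocatechin; 7 8-bromo-5,7,3',4',5'-penta-O-benzylepigallocatechin 3-O-(3,4,5-tri-O-benzylgallate)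
Product: 9 6,8-dibromo-penta-O-benzylepigallocatechin-(4β→6)-8-bromo-penta-O-benzylepigallocatechin 3-O-(tri-O-benzylgallate), via flavan-4-yl cation 8 (not isolated)
Conditions: 7 (1.5 equiv), TMSOTf (0.2 equiv), 4 Å MS, CH2Cl2, −78 → −20 °C; then Et3N
Reagents that add atoms: none
Why: TMSOTf should ionise the 4-(2-ethoxyethoxy) group to the flavan-4-yl cation 8, stabilised as a quinone-methide-type oxocarbenium ion by O1, O5 and O7, and C6 of 7 should attack it in a Friedel–Crafts alkylation; the closest known reaction type is the Lewis-acid-promoted condensation of 4-alkoxyflavan-3-ols with halogen-capped flavan-3-ol nucleophiles. No ring is closed. The single new stereocentre, C4 of the upper unit, is set by the substrate: in the half-chair cation the pseudo-axial 3-OH and the C2-aryl group both lie on the α-face, so the arene should enter on the β-face and give the 3,4-trans (4β, 4S) bond. Site selectivity on the nucleophile is secured by the C8 bromine, which leaves C6 as the only open position of its most electron-rich ring, the B-ring and galloyl ring being much less nucleophilic. Self-condensation of the electrophile is excluded because its own C6 and C8 carry bromine, and any O-alkylation at a 3-OH is reversible under the conditions whereas the C–C bond formation is not.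

Step 7
Reactants: 9 6,8-dibromo-penta-O-benzylepigallocatechin-(4β→6)-8-bromo-penta-O-benzylepigallocatechin 3-O-(tri-O-benzylgallate)
Product: 10 epigallocatechin-(4β→6)-epigallocatechin 3-O-gallate (target)
Conditions: H2 (1 atm), 20% Pd(OH)2/C, NaOAc (3.3 equiv), degassed THF/MeOH/H2O, rt; filtration under Ar, Sephadex LH-20
Reagents that add atoms: none
Why: Pd-catalysed hydrogenolysis should cleave all thirteen benzyl ethers and hydrodebrominate the three aryl bromides in one operation, with sodium acetate buffering the HBr so that the acid-labile interflavan bond and the gallate ester survive and no stereocentre is touched.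

Compound list
1 | (−)-epigallocatechin, (2R,3R) | O[C@@H]1Cc2c(O)cc(O)cc2O[C@@H]1c1cc(O)c(O)c(O)c1 | starting material
2 | 5,7,3',4',5'-penta-O-benzyl-(−)-epigallocatechin, (2R,3R), free 3-OH | O[C@@H]1Cc2c(OCc3ccccc3)cc(OCc3ccccc3)cc2O[C@@H]1c1cc(OCc2ccccc2)c(OCc2ccccc2)c(OCc2ccccc2)c1 | intermediate
3 | (2R,3R,4S)-4-(2-ethoxyethoxy)-5,7,3',4',5'-penta-O-benzylepigallocatechin (4β ether, trans to 3-OH) | CCOCCO[C@H]1c2c(OCc3ccccc3)cc(OCc3ccccc3)cc2O[C@H](c2cc(OCc3ccccc3)c(OCc3ccccc3)c(OCc3ccccc3)c2)[C@@H]1O | intermediate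
4 | (2R,3R,4S)-6,8-dibromo-4-(2-ethoxyethoxy)-5,7,3',4',5'-penta-O-benzylepigallocatechin | CCOCCO[C@H]1c2c(OCc3ccccc3)c(Br)c(OCc3ccccc3)c(Br)c2O[C@H](c2cc(OCc3ccccc3)c(OCc3ccccc3)c(OCc3ccccc3)c2)[C@@H]1O | intermediate
5 | 8-bromo-5,7,3',4',5'-penta-O-benzyl-(−)-epigallocatechin, (2R,3R) | O[C@@H]1Cc2c(OCc3ccccc3)cc(OCc3ccccc3)c(Br)c2O[C@@H]1c1cc(OCc2ccccc2)c(OCc2ccccc2)c(OCc2ccccc2)c1 | intermediate
6 | 3,4,5-tris(benzyloxy)benzoic acid | OC(=O)c1cc(OCc2ccccc2)c(OCc2ccccc2)c(OCc2ccccc2)c1 | starting material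
7 | 8-bromo-5,7,3',4',5'-penta-O-benzylepigallocatechin 3-O-(3,4,5-tri-O-benzylgallate), (2R,3R) | O=C(O[C@@H]1Cc2c(OCc3ccccc3)cc(OCc3ccccc3)c(Br)c2O[C@@H]1c1cc(OCc2ccccc2)c(OCc2ccccc2)c(OCc2ccccc2)c1)c1cc(OCc2ccccc2)c(OCc2ccccc2)c(OCc2ccccc2)c1 | intermediate
8 | flavan-4-yl cation from 4 (6,8-dibromo, pentabenzyl, 3-OH free; 2R,3R) | [CH+]1c2c(OCc3ccccc3)c(Br)c(OCc3ccccc3)c(Br)c2O[C@H](c2cc(OCc3ccccc3)c(OCc3ccccc3)c(OCc3ccccc3)c2)[C@@H]1O | intermediate (not isolated)
9 | 6,8-dibromo-penta-O-benzylepigallocatechin-(4β→6)-8-bromo-penta-O-benzylepigallocatechin 3-O-(tri-O-benzylgallate); upper (2R,3R,4S), lower (2R,3R) | O=C(O[C@@H]1Cc2c(c(Br)c(OCc3ccccc3)c([C@H]3c4c(OCc5ccccc5)c(Br)c(OCc5ccccc5)c(Br)c4O[C@H](c4cc(OCc5ccccc5)c(OCc5ccccc5)c(OCc5ccccc5)c4)[C@@H]3O)c2OCc2ccccc2)O[C@@H]1c1cc(OCc2ccccc2)c(OCc2ccccc2)c(OCc2ccccc2)c1)c1cc(OCc2ccccc2)c(OCc2ccccc2)c(OCc2ccccc2)c1 | intermediate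
10 | epigallocatechin-(4β→6)-epigallocatechin 3-O-gallate; upper (2R,3R,4S), lower (2R,3R) | O=C(O[C@@H]1Cc2c(cc(O)c([C@H]3c4c(O)cc(O)cc4O[C@H](c4cc(O)c(O)c(O)c4)[C@@H]3O)c2O)O[C@@H]1c1cc(O)c(O)c(O)c1)c1cc(O)c(O)c(O)c1 | target

Total step count: 7. Longest linear sequence: 5 steps (steps 1, 2, 3, 6, 7; the lower branch, steps 1, 4, 5, 6, 7, is equally long).

Steps most likely to fail

Step 6. Ionisation of the doubly bromine-flanked electrophile may be slow, and capture at the crowded C6 between two benzyloxy groups may be slower still. The cation could then be diverted into 3-O-alkylated oligomers or elimination. The fallback gives up complete blocking for kinetic control. It sets out from 3, which with NBS (1.0 equiv, CH2Cl2, −20 °C) should give the 8-monobromo 4β-(2-ethoxyethoxy) ether F1, whose 5- and 7-benzyloxy groups can stay in conjugation. F1 is added by syringe pump to 7 (4 equiv) and BF3·OEt2 in CH2Cl2 at −78 → −30 °C, so that the cation meets mainly 7. This should give the doubly 8-brominated tridecabenzyl dimer F2, with excess 7 recovered. F2 under the conditions of step 7 comes back to the route at 10.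

Step 7. Bromide and HBr released during the reduction may poison the catalyst, leave hindered benzyl ethers in place or cleave the interflavan bond. The fallback separates the two tasks. From 9, radical hydrodebromination (Bu3SnH, AIBN, toluene, 90 °C) should give the bromine-free tridecabenzyl dimer F3. F3 is then hydrogenolysed under neutral conditions (H2, Pd(OH)2/C, THF/MeOH/H2O) and comes back at 10.

Step 3. Bromination may run on to the B-ring, or adventitious HBr may strip the acid-labile C4 ether. The fallback inverts the order of operations. From 2, NBS (2.1 equiv, CH2Cl2, 0 °C) should give 6,8-dibromo-5,7,3',4',5'-penta-O-benzylepigallocatechin F4, a robust compound that can be purified by crystallisation. DDQ with 2-ethoxyethanol (1,2-dichloroethane, 40 °C) then installs the 4β ether and comes back at 4.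

Further compounds
F1 | step 6 | (2R,3R,4S)-8-bromo-4-(2-ethoxyethoxy)-5,7,3',4',5'-penta-O-benzylepigallocatechin | CCOCCO[C@H]1c2c(OCc3ccccc3)cc(OCc3ccccc3)c(Br)c2O[C@H](c2cc(OCc3ccccc3)c(OCc3ccccc3)c(OCc3ccccc3)c2)[C@@H]1O
F2 | step 6 | 8-bromo-penta-O-benzylepigallocatechin-(4β→6)-8-bromo-penta-O-benzylepigallocatechin 3-O-(tri-O-benzylgallate) | O=C(O[C@@H]1Cc2c(c(Br)c(OCc3ccccc3)c([C@H]3c4c(OCc5ccccc5)cc(OCc5ccccc5)c(Br)c4O[C@H](c4cc(OCc5ccccc5)c(OCc5ccccc5)c(OCc5ccccc5)c4)[C@@H]3O)c2OCc2ccccc2)O[C@@H]1c1cc(OCc2ccccc2)c(OCc2ccccc2)c(OCc2ccccc2)c1)c1cc(OCc2ccccc2)c(OCc2ccccc2)c(OCc2ccccc2)c1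
F3 | step 7 | penta-O-benzylepigallocatechin-(4β→6)-penta-O-benzylepigallocatechin 3-O-(tri-O-benzylgallate) | O=C(O[C@@H]1Cc2c(cc(OCc3ccccc3)c([C@H]3c4c(OCc5ccccc5)cc(OCc5ccccc5)cc4O[C@H](c4cc(OCc5ccccc5)c(OCc5ccccc5)c(OCc5ccccc5)c4)[C@@H]3O)c2OCc2ccccc2)O[C@@H]1c1cc(OCc2ccccc2)c(OCc2ccccc2)c(OCc2ccccc2)c1)c1cc(OCc2ccccc2)c(OCc2ccccc2)c(OCc2ccccc2)c1
F4 | step 3 | 6,8-dibromo-5,7,3',4',5'-penta-O-benzyl-(−)-epigallocatechin | O[C@@H]1Cc2c(OCc3ccccc3)c(Br)c(OCc3ccccc3)c(Br)c2O[C@@H]1c1cc(OCc2ccccc2)c(OCc2ccccc2)c(OCc2ccccc2)c1
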